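The constants are assumed; the run is a simulation.

A slurry invites counting what is made, so I counted the fraction left instead.

    dissolved substrate + partner → target (k1 = 0.103 L mol⁻¹ s⁻¹)
    partner ⇌ dormant form (K2 = 0.31, k2 = 0.00333 s⁻¹)
    partner + protic impurity → quenched reagent (k3 = 11.6 L mol⁻¹ s⁻¹)
    solid substrate ⇌ dissolved substrate, rate k4*(cs4 - [dissolved substrate]) while solid is left; crystals form when [dissolved substrate] > cs4 (cs4 = 6.8 mM, k4 = 9.16 × 10⁻⁴ s⁻¹)
    target ⇌ isomer of the product (K5 = 0.91, k5 = 0.00305 s⁻¹)

solid substrate 0.020 M; partner 3.00 equiv; protic impurity 4.00 mM; time 2.5 h

- solid substrate is a solid; its amount is given per volume of the solution
- at the start none of the solid substrate is in solution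
- run time (flask): 2.5 h

1. the target standing at 2.5 h, as a percentage of the solid substrate charged
2. the change that raises the amount of target at 2.5 h, in percent of the solid substrate charged most ("none" if none brings more than 2 percentage points) (epsilon / gamma / alpha / none)
3. amount of target at 2.5 h, in percent of the solid substrate charged, after epsilon

- epsilon: doubling the amount of partner, all else as stated
- gamma: doubling the solubility in step 4, all else as stated
- alpha: doubling the dissolution coefficient of step 4, all else as stated

1. I took step 1 by itself, with the substrate dissolved from the start. In this pseudo-first-order picture, dissolved substrate had a half-life of 1.9 min at charged partner. That is far shorter than the run, so its fraction left was negligible and target stood at the full charge.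

2. I added the losses of partner. Step 3 consumed 4.00 mM of it. The half-life of partner by that step, with protic impurity held at its charge, was 0.25 min. Step 2 relaxed with a half-life of 0.821 min, short against the run. So free [partner] began near 42.7 mM and ended near 27.5 mM. Even there, dissolved substrate had a half-life of 4.08 min, shorter than the run. In this picture, target stayed at the full charge.

3. I added the solid. With feed balancing consumption at the early free [partner], [dissolved substrate] held near 1.17 mM, and the solid dissolved at 18.6 mM h⁻¹. The charge divided by this rate is the clearing time, where the straight line of solid left meets zero. I got 1.08 h, shorter than the run. The remaining time held 20.9 of those late half-lives of dissolved substrate, so in this picture its fraction left stayed negligible and target was unchanged.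

4. I added the isomer. Step 5 relaxes with a half-life of 1.80 min, short against the run. So target kept the share 52.4 % of what had reacted, and I committed to that. Epsilon, gamma and alpha each act on a clearing time already inside the run, and the share does not contain them. So I chose none, with 52.4 % after epsilon as well.

5. The forecast gave 52.4 %, none and 52.4 %, holding that “Target and isomer then equilibrate within minutes”.

6. The simulation gave 52.4 %, none and 52.4 %.

In this flask the solid read 0 % at 1.25 h, later than the clearing time. The neighbouring flask, stopped at 40 min with its amounts held, lay inside the clearing time. My line gave 38.3 % of the solid left in that flask, and it read 38.0 %. My steady level gave 5.86 % dissolved, and it read 6.88 %. Taking both from the charge and applying the share gave 29.3 % target, and that flask read 30.7 %.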